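All runs were computed for substances that don't exist, and the scatter is random.

The product in the spring run gained 2.50 mM over its last 19.0 min and stood at 0.1258 M from 0.150 M of substrate, so I wanted a number that reads a stalling flask without a rate law for the stall.

| flask | substrate | partner | free catalyst | time |
|---|---|---|---|---|
| spring | 0.150 M | 0.450 M | 0.00450 M |  |
| midnight | 0.0900 M | 0.390 M | 0.00450 M |  |
| dusk | 0.150 M | 0.450 M | 0.00220 M |  |
| dawn | 0.300 M | 0.450 M | 0.00450 M |  |
| summer | 0.150 M | 0.450 M | 9.80 × 10⁻⁴ M | 74 min |

- spring run (time / min: [product] / M): 4.2: 0.0605; 13: 0.0973; 24: 0.1120; 39: 0.1206; 55: 0.1233; 74: 0.1258
- midnight run (time / min: [product] / M): 4.2: 0.0336; 13: 0.0567; 24: 0.0671; 39: 0.0711; 55: 0.0754; 74: 0.0756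
- dusk run (time / min: [product] / M): 4.2: 0.0332; 13: 0.0635; 24: 0.0756; 39: 0.0851; 55: 0.0892; 74: 0.0919
- dawn run (time / min: [product] / M): 4.2: 0.1130; 13: 0.1800; 24: 0.2045; 39: 0.2190; 55: 0.2244; 74: 0.2300

(readings scatter by 8 × 10⁻⁴ M)

1. the exponent of [free catalyst] in the starting rate at the charge of the spring run (at the point where two percent of the substrate have become product)
2. the exponent of [partner] in the starting rate at the charge of the spring run (at the point where two percent of the substrate have become product)
3. the midnight run starts with 0.0600 M less of substrate and of partner than the spring run, and with no product. Compared where both hold the same amount of substrate, once fifteen percent of what the midnight run was charged with has turned into product, is the midnight run faster, slower or alike (within a tenth)?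
4. product in the summer run at 74 min, as a share of the substrate charged

- Overall: substrate + partner -> product, with free catalyst as catalyst.
- Constant volume, constant temperature.
- "The second partner" is partner.
- An order is taken over about fifteen percent of the charge, up and down.

I followed one substrate molecule, from the limiting reagent at 0.150 M against 0.450 M of partner in the spring run. If the rate is first order in substrate and in free catalyst, that molecule's chance of surviving to 74 min is an exponential with the charged catalyst in its exponent. I therefore took the dose, the natural logarithm of substrate charged over substrate left at 74 min, divided by the free catalyst charged.

I turned the substrate first. By hand, first order keeps the share converted when the charge changes. The dawn run, with twice the substrate of the spring run, reached 37.7% at 4.2 min against 40.3% in the spring run, which I accepted as close to order one.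

Next I turned the catalyst. By hand, the rate follows the charge. The dusk run was charged 0.00220 M of free catalyst against 0.00450 M in the spring run, and at 4.2 min the logarithm of substrate charged over substrate left read 0.250 in the dusk run against 0.516 in the spring run, so:

order in free catalyst = ln(0.484) / ln(0.489) = 1.01

Last I turned the partner. By hand, with order one in substrate, the logarithm follows the partner held. At 4.2 min it read 0.467 in the midnight run against 0.516 in the spring run, and I took each run's mean partner as its charge less half its product, so:

order in partner = ln(0.905) / ln(0.889) = 0.848

From this one early reading I took order one in partner.

The midnight run was charged 0.0600 M short of the spring run in both, and the spring run had made 0.0605 M by 4.2 min, so from there the two held like amounts of substrate, in a same-excess comparison. The spring run then gained 0.0368 M in 8.80 min, while the midnight run gained 0.0336 M in its first 4.2 min. I called the midnight run faster.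

For the summer run, the dusk run gave a dose of 431 M⁻¹, and the spring run gave 405 M⁻¹, which is lower. The spring run, which made more product than the dusk run, had the smaller dose, so I slid along that line:

first pass: share = 34.5%, product 0.0517 M

corrected dose = 462 M⁻¹

share = 36.4%

The forecast gave orders 1 and 1, faster, and 37%, holding that “the catalyst dies on the clock”.

The simulation gave 36.7% for the summer run, orders 1.0 in free catalyst and 1.0 in partner, and the midnight run faster.

    free catalyst + substrate + partner → product + free catalyst (82.80 M⁻² min⁻¹)
    2 partner → lost reagent (0.1290 M⁻¹ min⁻¹)
    free catalyst → spent catalyst (0.01734 min⁻¹)

The fit with the main steps alone had put the summer run at 59.0%, which is 22 percentage points above the simulated share. Read back through the logarithm, the summer run's share is a dose of 467 M⁻¹, larger than the 431 M⁻¹ of the dusk run by a factor of 1.08.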